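**Strategy.** The route rests on disconnecting C7–C11 of the α-methylene-γ-butyrolactone (ring O–C6–C7–C11–C12). C11 is the α-carbon of an acrylate on the C6 oxygen and C7 is the β-carbon of a C7=C8–C9(=O) enone, so a trimethylphosphine-catalysed Rauhut–Currier annulation closes the lactone, forms C7–C11, sets C7 and restores the C11=C13 methylene in one operation. Its precursor is the ten-membered carbocycle bridged by the furanone oxygen (C3–O–C10) that carries the (Z)-C4=C5 alkene, the (Z)-C7=C8–C9 enone and the C6 acrylate; the enone is unmasked last. C8 and C9 are then oxygenated through a C8=C9 alkene and its epoxide.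

Key step: step 14

Remark on numbering: germacrane-type locants are used (C1 furanone ketone, C2=C3, ring oxygen between C3 and C10, C4(CH3)=C5, C6 to C10 in the macrocycle, lactone carbons C11 to C13, C14 on C10, C15 on C4); α and β refer to the usual drawing with H7 α.
Remark on configuration: the target is (6R,7S,8S,9R,10R); C6 is S by the CIP rules up to compound 26 and R from compound 27 on, only because C7 outranks C5 once the lactone is closed.
Remark on design: C9 stays a carbinol through the palladium coupling, the furanone closure and the metathesis, and O6 is acylated before C9 is oxidised, so that no vinyl ketone meets a palladium catalyst and no free (Z)-γ-hydroxy enone (prone to transannular hemiketal formation) is ever exposed.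
Assumption: the C9 carbinol made in step 7 is carried as a mixture of epimers until step 13, and the C9 carbinol of step 15 until step 16; neither centre survives.

Step 1
Reactants: 1 but-2-yn-1-ol
Product: 3 (Z)-3-iodobut-2-en-1-ol, via alkenylaluminate 2 (not isolated)
Conditions: NaAlH2(OCH2CH2OCH3)2, THF, 0 °C to rt; then I2, THF, −78 to 0 °C
Reagents that add atoms: iodine, II
Why: trans-hydroalumination of the propargylic alcohol through its alkoxyaluminate places aluminium on C3 cis to the CH2O group, and iodinolysis with retention gives the (Z)-vinyl iodide that fixes the C4=C5 geometry.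

Step 2
Reactants: 3 (Z)-3-iodobut-2-en-1-ol
Product: 4 (Z)-3-iodobut-2-enal
Conditions: MnO2 (excess), CH2Cl2, rt, dark
Reagents that add atoms: none
Why: MnO2 oxidation of an allylic alcohol stops at the enal and should leave the vinyl iodide and its geometry untouched.

Step 3
Reactants: 4 (Z)-3-iodobut-2-enal; 5 vinylmagnesium bromide
Product: 7 (3S,4Z)-5-iodohexa-1,4-dien-3-ol, via divinylzinc 6 (not isolated)
Conditions: 5, ZnCl2, THF/toluene, 0 °C; N,N,N′,N′-tetraethylethylenediamine; (−)-MIB [(2S)-3-exo-morpholinoisoborneol, 10 mol%]; 4, toluene, −30 to 0 °C; H2O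
Reagents that add atoms: none
Why: amino-alcohol-catalysed enantioselective addition of an alkenylzinc reagent to an enal, in which the (−)-MIB zinc alkoxide is expected to deliver vinyl to the Si face and so give the (S)-carbinol (future C6), while the diamine sequesters the magnesium salts that would cause a racemic background reaction.

Step 4
Reactants: 7 (3S,4Z)-5-iodohexa-1,4-dien-3-ol
Product: 8 triethyl{[(3S,4Z)-5-iodohexa-1,4-dien-3-yl]oxy}silane
Conditions: Et3SiCl, imidazole, CH2Cl2, 0 °C
Reagents that add atoms: chlorotriethylsilane, CC[Si](CC)(CC)Cl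
Why: standard silylation of a secondary allylic alcohol; the silyl ether masks O6 during the organometallic steps and is removed together with the C9 silyl ether in step 10.

Step 5
Reactants: 8 triethyl{[(3S,4Z)-5-iodohexa-1,4-dien-3-yl]oxy}silane; 9 ethynylmagnesium bromide
Product: 11 triethyl{[(3S,4Z)-5-methylhepta-1,4-dien-6-yn-3-yl]oxy}silane, via ethynylzinc bromide 10 (not isolated)
Conditions: 9, ZnBr2, THF, 0 °C; then 8, Pd(PPh3)4 (5 mol%), THF, rt
Reagents that add atoms: none
Why: Negishi coupling of an alkynylzinc halide with a vinyl iodide under zerovalent palladium catalysis proceeds with retention of the (Z) geometry and gives the terminal enyne (C2, C3 on C4) directly.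

Step 6
Reactants: 12 (S)-lactic acid
Product: 13 (2S,5S)-2-tert-butyl-5-methyl-1,3-dioxolan-4-one
Conditions: pivalaldehyde, TsOH (cat.), pentane, reflux (Dean–Stark); crystallisation at −78 °C
Reagents that add atoms: pivalaldehyde, CC(C)(C)C=O
Why: acid-catalysed acetalisation of the α-hydroxy acid gives mainly the cis-dioxolanone, purified by cold crystallisation, which stores the lactate configuration in the acetal centre (self-regeneration of stereocentres).

Step 7
Reactants: 13 (2S,5S)-2-tert-butyl-5-methyl-1,3-dioxolan-4-one; 14 acrolein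
Product: 17 (2S,5R)-2-tert-butyl-5-methyl-5-[1-(triethylsilyloxy)prop-2-en-1-yl]-1,3-dioxolan-4-one (both epimers at the silyloxy carbon), via lithium enolate 15 (not isolated), via lithium aldolate 16 (not isolated)
Conditions: LiN(iPr)2, THF, −78 °C; 14, −78 °C; Et3SiOTf, −78 to −40 °C
Reagents that add atoms: triethylsilyl trifluoromethanesulfonate, CC[Si](CC)(CC)OS(=O)(=O)C(F)(F)F
Why: aldol 1,2-addition of the dioxolanone enolate to acrolein occurs anti to the tert-butyl group, so the quaternary carbon (future C10) forms with overall retention as the (R) centre; the aldolate is silylated in the flask, and the carbinol configuration (future C9) does not matter.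

Step 8
Reactants: 11 triethyl{[(3S,4Z)-5-methylhepta-1,4-dien-6-yn-3-yl]oxy}silane; 17 (2S,5R)-2-tert-butyl-5-methyl-5-[1-(triethylsilyloxy)prop-2-en-1-yl]-1,3-dioxolan-4-one
Product: 20 (3S,4Z,9R)-9-hydroxy-5,9-dimethyl-3,10-bis(triethylsilyloxy)dodeca-1,4,11-trien-6-yn-8-one (C10 epimers), via lithium acetylide 18 (not isolated), via lithium hemiketal alkoxide 19 (not isolated)
Conditions: 11, n-BuLi, THF, −78 °C; 17, −78 °C; AcOH, −78 °C; aqueous work-up
Reagents that add atoms: none
Why: acyl substitution at a lactone-type carbonyl by a lithium acetylide; the tetrahedral lithium hemiketal should persist at −78 °C and collapse only after the cold acetic acid quench, releasing pivalaldehyde and the α′-hydroxy ynone (C1–C2 bond) without over-addition or base-induced silyl migration.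

Step 9
Reactants: 20 (3S,4Z,9R)-9-hydroxy-5,9-dimethyl-3,10-bis(triethylsilyloxy)dodeca-1,4,11-trien-6-yn-8-one
Product: 21 (2R)-2-methyl-5-[(2Z,4S)-4-(triethylsilyloxy)hexa-2,5-dien-2-yl]-2-[1-(triethylsilyloxy)prop-2-en-1-yl]furan-3(2H)-one
Conditions: (p-CF3C6H4)3PAuCl (5 mol%), AgOTf (5 mol%), toluene, rt
Reagents that add atoms: none
Why: gold-catalysed 5-endo-dig cycloisomerisation (intramolecular oxa-Michael addition) of the tertiary hydroxyl onto the ynone builds the 3(2H)-furanone and the C3–O–C10 bridge without touching C10.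

Step 10
Reactants: 21 (2R)-2-methyl-5-[(2Z,4S)-4-(triethylsilyloxy)hexa-2,5-dien-2-yl]-2-[1-(triethylsilyloxy)prop-2-en-1-yl]furan-3(2H)-one
Product: 22 (2R)-5-[(2Z,4S)-4-hydroxyhexa-2,5-dien-2-yl]-2-(1-hydroxyprop-2-en-1-yl)-2-methylfuran-3(2H)-one
Conditions: HF·pyridine, pyridine, THF, 0 °C to rt
Reagents that add atoms: none
Why: buffered HF cleaves both triethylsilyl ethers under mildly acidic conditions, which avoid the retro-aldol cleavage that base could trigger at the C9 carbinol β to the furanone ketone.

Step 11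
Reactants: 22 (2R)-5-[(2Z,4S)-4-hydroxyhexa-2,5-dien-2-yl]-2-(1-hydroxyprop-2-en-1-yl)-2-methylfuran-3(2H)-one
Product: 23 (4Z,6S,7Z,10R)-3,10-epoxy-6,9-dihydroxy-4,10-dimethylcyclodeca-2,4,7-trien-1-one (C9 epimers)
Conditions: second-generation Grubbs catalyst (10 mol%), 1,4-benzoquinone (20 mol%), toluene (1 mM), 80 °C
Reagents that add atoms: none
Why: ring-closing metathesis of the two allylic-alcohol vinyl groups forms C7=C8; the (Z)-C4=C5 alkene, the planar furanone and quaternary C10 pre-organise the chain, the bridged ring is expected to accommodate only the (Z)-alkene, and benzoquinone suppresses ruthenium hydride isomerisation of the allylic alcohols.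

Step 12
Reactants: 23 (4Z,6S,7Z,10R)-3,10-epoxy-6,9-dihydroxy-4,10-dimethylcyclodeca-2,4,7-trien-1-one; 24 acryloyl chloride
Product: 25 (4Z,6S,7Z,10R)-3,10-epoxy-9-hydroxy-4,10-dimethyl-1-oxocyclodeca-2,4,7-trien-6-yl acrylate (C9 epimers)
Conditions: 24 (1.1 equiv), iPr2NEt, CH2Cl2, −78 to −40 °C
Reagents that add atoms: none
Why: acylation with an acid chloride should take place at the bis-allylic C6 hydroxyl, because the C9 hydroxyl is neopentylic (next to quaternary C10) and much more hindered.

Step 13
Reactants: 25 (4Z,6S,7Z,10R)-3,10-epoxy-9-hydroxy-4,10-dimethyl-1-oxocyclodeca-2,4,7-trien-6-yl acrylate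
Product: 26 (4Z,6S,7Z,10R)-3,10-epoxy-4,10-dimethyl-1,9-dioxocyclodeca-2,4,7-trien-6-yl acrylate
Conditions: Dess–Martin periodinane, CH2Cl2, 0 °C to rt
Reagents that add atoms: none
Why: Dess–Martin oxidation of the remaining allylic C9 alcohol unmasks the (Z)-enone only after O6 is acylated, and both C9 epimers converge on one ketone.

Step 14
Reactants: 26 (4Z,6S,7Z,10R)-3,10-epoxy-4,10-dimethyl-1,9-dioxocyclodeca-2,4,7-trien-6-yl acrylate
Product: 27 (6R,7S,10R)-3,10-epoxy-1,9-dioxogermacra-2,4Z,11(13)-trien-12,6-olide (trans-fused lactone)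
Conditions: PMe3 (0.3 equiv), t-AmOH (0.01 M), rt, argon
Reagents that add atoms: none
Why: PMe3 adds reversibly to the acrylate terminus C13 and the resulting ester enolate (C11) adds to the enone β-carbon C7; proton transfer from C11 to the C8/C9 enolate and loss of the phosphine then restore the C11=C13 double bond. The closest known reaction type is the phosphine-catalysed intramolecular Rauhut–Currier cyclisation of γ-acryloyloxy enones to α-methylene-γ-butyrolactones. The lactone ring (O–C6–C7–C11–C12) closes in the 5-exo-trig mode, the C7=C8 bond lying outside the new ring. The new stereocentre C7 is controlled by C6: allylic 1,3-strain in the (Z)-enone holds H6 in the enone plane, the macrocyclic bond C6–C5 covers the inner face, and the acrylate on O6 reaches C7 from the outer face, which places H7 anti to H6 (trans fusion, 7S); reversibility of the Michael step should reinforce this more stable fusion. The step needs chemoselectivity and the absence of base-induced loss of the γ-acyloxy group: only the pairing of acrylate α-carbon with enone β-carbon is productive, since the enone-derived enolate would have to close a seven-membered ring, and the weakly basic phosphine in a tertiary alcohol should spare the allylic ester.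

Step 15
Reactants: 27 (6R,7S,10R)-3,10-epoxy-1,9-dioxogermacra-2,4Z,11(13)-trien-12,6-olide
Product: 28 (6R,7S,10R)-3,10-epoxy-9-hydroxy-1-oxogermacra-2,4Z,11(13)-trien-12,6-olide (C9 epimers)
Conditions: NaBH4, CeCl3·7H2O, MeOH/THF, −78 °C
Reagents that add atoms: none
Why: Luche reduction adds hydride 1,2 to the activated C9 ketone at low temperature and should leave the vinylogous-ester carbonyl C1, the lactone and the conjugated methylene untouched; the new carbinol centre is removed in step 16.

Step 16
Reactants: 28 (6R,7S,10R)-3,10-epoxy-9-hydroxy-1-oxogermacra-2,4Z,11(13)-trien-12,6-olide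
Product: 29 (6R,7S,10R)-3,10-epoxy-1-oxogermacra-2,4Z,8Z,11(13)-tetraen-12,6-olide
Conditions: Burgess reagent, toluene, 70 °C
Reagents that add atoms: none
Why: Burgess dehydration, in which the sulfamate of the C9 alcohol undergoes thermal syn-elimination with a C8 hydrogen (the only β-hydrogens), should give the ring-cis C8=C9 alkene under neutral conditions.

Step 17
Reactants: 29 (6R,7S,10R)-3,10-epoxy-1-oxogermacra-2,4Z,8Z,11(13)-tetraen-12,6-olide
Product: 30 (6R,7S,8R,9R,10R)-3,10:8,9-diepoxy-1-oxogermacra-2,4Z,11(13)-trien-12,6-olide (8α,9α-epoxide)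
Conditions: dimethyldioxirane (1.1 equiv), acetone/CH2Cl2, −20 to 0 °C
Reagents that add atoms: dimethyldioxirane, CC1(C)OO1
Why: epoxidation by the neutral oxidant should occur at the only unconjugated alkene; with H7 held in the alkene plane by allylic strain against C10, the macrocyclic arc C6–C5–C4–C3–C2–C1 covers one face, so the oxidant is expected on the open face that carries C11 and C14, giving the (8R,9R)-epoxide whose C9–O bond already has the target configuration.

Step 18
Reactants: 30 (6R,7S,8R,9R,10R)-3,10:8,9-diepoxy-1-oxogermacra-2,4Z,11(13)-trien-12,6-olide; 31 isovaleric acid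
Product: 32 (6R,7S,8S,9R,10R)-3,10-epoxy-9-hydroxy-8-(3-methylbutanoyloxy)-1-oxogermacra-2,4Z,11(13)-trien-12,6-olide
Conditions: 31 (excess), (CH3)2CHCH2CO2Cs (0.2 equiv), DMF, 50 °C
Reagents that add atoms: none
Why: SN2 ring opening of the epoxide by carboxylate is expected at C8, because C9 is neopentylic and adjacent to the electron-poor C10; inversion at C8 and retention at C9 give the (8S)-ester and the (9R)-alcohol, so the trans relationship of the two oxygens follows from the mechanism.

Step 19
Reactants: 32 (6R,7S,8S,9R,10R)-3,10-epoxy-9-hydroxy-8-(3-methylbutanoyloxy)-1-oxogermacra-2,4Z,11(13)-trien-12,6-olide; 33 acetic anhydride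
Product: 34 (6R,7S,8S,9R,10R)-9-acetoxy-3,10-epoxy-8-(3-methylbutanoyloxy)-1-oxogermacra-2,4Z,11(13)-trien-12,6-olide (CNP0255553.1)
Conditions: 33, DMAP (cat.), pyridine, CH2Cl2, 0 °C
Reagents that add atoms: none
Why: DMAP-catalysed acetylation of the hindered secondary C9 hydroxyl completes the target; mild base and low temperature are chosen to avoid 8-to-9 acyl migration and retro-aldol cleavage.

**Compound list**

1 | but-2-yn-1-ol | CC#CCO | starting material
2 | sodium 2,2-bis(2-methoxyethoxy)-3-methyl-2,5-dihydro-1,2-oxaaluminol-2-uide (cyclic alkenylaluminate) | CC1=CCO[Al-]1(OCCOC)OCCOC.[Na+] | intermediate (not isolated)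
3 | (Z)-3-iodobut-2-en-1-ol | C/C(I)=C/CO | intermediate
4 | (Z)-3-iodobut-2-enal | C/C(I)=C/C=O | intermediate
5 | vinylmagnesium bromide | C=C[Mg]Br | starting material
6 | divinylzinc | C=C[Zn]C=C | intermediate (not isolated)
7 | (3S,4Z)-5-iodohexa-1,4-dien-3-ol | O[C@@H](C=C)/C=C(/C)I | intermediate
8 | triethyl{[(3S,4Z)-5-iodohexa-1,4-dien-3-yl]oxy}silane | CC[Si](CC)(CC)O[C@@H](C=C)/C=C(/C)I | intermediate
9 | ethynylmagnesium bromide | C#C[Mg]Br | starting material
10 | ethynylzinc bromide | C#C[Zn]Br | intermediate (not isolated)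
11 | triethyl{[(3S,4Z)-5-methylhepta-1,4-dien-6-yn-3-yl]oxy}silane | CC[Si](CC)(CC)O[C@@H](C=C)/C=C(/C)C#C | intermediate
12 | (S)-lactic acid | C[C@H](O)C(=O)O | starting material
13 | (2S,5S)-2-tert-butyl-5-methyl-1,3-dioxolan-4-one | C[C@@H]1O[C@@H](OC1=O)C(C)(C)C | intermediate
14 | acrolein | C=CC=O | starting material
15 | lithium (2S)-2-tert-butyl-5-methyl-1,3-dioxol-4-olate (enolate of 13) | CC1=C(O[Li])O[C@@H](C(C)(C)C)O1 | intermediate (not isolated)
16 | lithium 1-[(2S,4R)-2-tert-butyl-4-methyl-5-oxo-1,3-dioxolan-4-yl]prop-2-en-1-olate (aldolate, carbinol epimers) | C[C@]1(C(O[Li])C=C)O[C@@H](OC1=O)C(C)(C)C | intermediate (not isolated)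
17 | (2S,5R)-2-tert-butyl-5-methyl-5-[1-(triethylsilyloxy)prop-2-en-1-yl]-1,3-dioxolan-4-one (epimers at the silyloxy carbon) | C[C@]1(C(O[Si](CC)(CC)CC)C=C)O[C@@H](OC1=O)C(C)(C)C | intermediate
18 | lithium acetylide of 11 | CC[Si](CC)(CC)O[C@@H](C=C)/C=C(/C)C#C[Li] | intermediate (not isolated)
19 | lithium (2S,5R)-2-tert-butyl-5-methyl-4-[(3Z,5S)-3-methyl-5-(triethylsilyloxy)hepta-3,6-dien-1-yn-1-yl]-5-[1-(triethylsilyloxy)prop-2-en-1-yl]-1,3-dioxolan-4-olate (hemiketal alkoxide, C4 epimers) | CC[Si](CC)(CC)O[C@@H](C=C)/C=C(/C)C#CC1(O[Li])O[C@@H](C(C)(C)C)O[C@]1(C)C(O[Si](CC)(CC)CC)C=C | intermediate (not isolated)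
20 | (3S,4Z,9R)-9-hydroxy-5,9-dimethyl-3,10-bis(triethylsilyloxy)dodeca-1,4,11-trien-6-yn-8-one (C10 epimers) | C=C[C@H](O[Si](CC)(CC)CC)/C=C(/C)C#CC(=O)[C@](C)(O)C(O[Si](CC)(CC)CC)C=C | intermediate
21 | (2R)-2-methyl-5-[(2Z,4S)-4-(triethylsilyloxy)hexa-2,5-dien-2-yl]-2-[1-(triethylsilyloxy)prop-2-en-1-yl]furan-3(2H)-one | C=C[C@H](O[Si](CC)(CC)CC)/C=C(/C)C1=CC(=O)[C@](C)(O1)C(O[Si](CC)(CC)CC)C=C | intermediate
22 | (2R)-5-[(2Z,4S)-4-hydroxyhexa-2,5-dien-2-yl]-2-(1-hydroxyprop-2-en-1-yl)-2-methylfuran-3(2H)-one | C=C[C@H](O)/C=C(/C)C1=CC(=O)[C@](C)(O1)C(O)C=C | intermediate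
23 | (4Z,6S,7Z,10R)-3,10-epoxy-6,9-dihydroxy-4,10-dimethylcyclodeca-2,4,7-trien-1-one (C9 epimers) | OC1/C=C\[C@H](O)/C=C(/C)C2=CC(=O)[C@]1(C)O2 | intermediate
24 | acryloyl chloride | C=CC(Cl)=O | starting material
25 | (4Z,6S,7Z,10R)-3,10-epoxy-9-hydroxy-4,10-dimethyl-1-oxocyclodeca-2,4,7-trien-6-yl acrylate (C9 epimers) | OC1/C=C\[C@H](OC(=O)C=C)/C=C(/C)C2=CC(=O)[C@]1(C)O2 | intermediate
26 | (4Z,6S,7Z,10R)-3,10-epoxy-4,10-dimethyl-1,9-dioxocyclodeca-2,4,7-trien-6-yl acrylate (key-step precursor) | O=C1/C=C\[C@H](OC(=O)C=C)/C=C(/C)C2=CC(=O)[C@]1(C)O2 | intermediate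
27 | (6R,7S,10R)-3,10-epoxy-1,9-dioxogermacra-2,4Z,11(13)-trien-12,6-olide (key-step product) | C=C1C(=O)O[C@@H]2/C=C(/C)C3=CC(=O)[C@](C)(O3)C(=O)C[C@@H]12 | intermediate
28 | (6R,7S,10R)-3,10-epoxy-9-hydroxy-1-oxogermacra-2,4Z,11(13)-trien-12,6-olide (C9 epimers) | C=C1C(=O)O[C@@H]2/C=C(/C)C3=CC(=O)[C@](C)(O3)C(O)C[C@@H]12 | intermediate
29 | (6R,7S,10R)-3,10-epoxy-1-oxogermacra-2,4Z,8Z,11(13)-tetraen-12,6-olide | C=C1C(=O)O[C@@H]2/C=C(/C)C3=CC(=O)[C@](C)(O3)/C=C\[C@@H]12 | intermediate
30 | (6R,7S,8R,9R,10R)-3,10:8,9-diepoxy-1-oxogermacra-2,4Z,11(13)-trien-12,6-olide | C=C1C(=O)O[C@@H]2/C=C(/C)C3=CC(=O)[C@](C)(O3)[C@@H]4O[C@@H]4[C@@H]12 | intermediate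
31 | isovaleric acid | CC(C)CC(=O)O | starting material
32 | (6R,7S,8S,9R,10R)-3,10-epoxy-9-hydroxy-8-(3-methylbutanoyloxy)-1-oxogermacra-2,4Z,11(13)-trien-12,6-olide | C=C1C(=O)O[C@@H]2/C=C(/C)C3=CC(=O)[C@](C)(O3)[C@H](O)[C@@H](OC(=O)CC(C)C)[C@@H]12 | intermediate
33 | acetic anhydride | CC(=O)OC(C)=O | starting material
34 | (6R,7S,8S,9R,10R)-9-acetoxy-3,10-epoxy-8-(3-methylbutanoyloxy)-1-oxogermacra-2,4Z,11(13)-trien-12,6-olide | C=C1C(=O)O[C@@H]2/C=C(/C)C3=CC(=O)[C@](C)(O3)[C@H](OC(C)=O)[C@@H](OC(=O)CC(C)C)[C@@H]12 | target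

**Step count.** Total: 19 steps. Longest linear sequence: 17 steps (steps 1 to 5, then 8 to 19).

**Steps most likely to fail**

1. Step 14 (key annulation). The phosphonium enolate may not cyclise onto the strained macrocyclic (Z)-enone: acrylate oligomerisation, phosphine-triggered loss of the allylic acyloxy group or attack on the other face of C7 (cis fusion) could take over. The fallback sets out from 23 and comes back at 27. O6 of 23 is esterified with diethylphosphonoacetic acid (DCC, DMAP cat., CH2Cl2, 0 °C) to give the C6 (diethoxyphosphoryl)acetate F1. Dess–Martin oxidation of the C9 alcohol gives the enone phosphonoacetate F2. Intramolecular Michael addition of the stabilised phosphonate carbanion to C7 (LiCl, iPr2NEt, MeCN, rt; reversible, so the trans fusion should prevail) gives the α-(diethoxyphosphoryl) lactone F3. Horner–Wadsworth–Emmons reaction of F3 with aqueous formaldehyde (K2CO3, THF, 0 °C) installs the C11=C13 methylene and delivers 27.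

2. Step 11 (ring-closing metathesis). Closure of the strained bridged ring may be slower than intermolecular metathesis, giving oligomers, or than ruthenium-mediated isomerisation of the allylic alcohols to ketones. The fallback sets out from 22 and comes back at 23. The two hydroxyls of 22 are tied together with iPr2Si(OTf)2 (2,6-lutidine, CH2Cl2, high dilution) as the cyclic di-isopropylsilylene acetal F4. Metathesis of F4 (second-generation Grubbs catalyst, toluene, 60 °C) then only has to close a seven-membered 1,3-dioxa-2-silacycloheptene, which enforces the (Z)-alkene and masks both alcohols, giving the silylene-bridged macrocycle F5. HF·pyridine removes the tether and returns 23.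

3. Step 18 (epoxide opening). The bulky carboxylate has to reach C8 from the concave side of the ring and may react too slowly, so that the epoxide is recovered or isomerises. The fallback sets out from 30 and comes back at 32. Acid-catalysed hydration (HClO4 cat., THF/H2O, 0 °C to rt) uses a small nucleophile and a looser transition state for the same anti opening at C8 and should give the 8β,9α-diol F6. The less hindered C8 hydroxyl of F6 is then acylated selectively with isovaleric anhydride (DMAP cat., pyridine, CH2Cl2, −20 °C), the neopentylic C9 hydroxyl remaining free, to give 32.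

**Further compounds**

F1 | step 14 | (4Z,6S,7Z,10R)-3,10-epoxy-9-hydroxy-4,10-dimethyl-1-oxocyclodeca-2,4,7-trien-6-yl (diethoxyphosphoryl)acetate (C9 epimers) | OC1/C=C\[C@H](OC(=O)CP(=O)(OCC)OCC)/C=C(/C)C2=CC(=O)[C@]1(C)O2
F2 | step 14 | (4Z,6S,7Z,10R)-3,10-epoxy-4,10-dimethyl-1,9-dioxocyclodeca-2,4,7-trien-6-yl (diethoxyphosphoryl)acetate | O=C1/C=C\[C@H](OC(=O)CP(=O)(OCC)OCC)/C=C(/C)C2=CC(=O)[C@]1(C)O2
F3 | step 14 | trans-fused 11-(diethoxyphosphoryl)-3,10-epoxy-1,9-dioxo-13-norgermacra-2,4Z-dien-12,6-olide (C11 epimers) | CCOP(=O)(OCC)C1C(=O)O[C@@H]2/C=C(/C)C3=CC(=O)[C@](C)(O3)C(=O)C[C@@H]12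
F4 | step 11 | cyclic di-isopropylsilylene acetal of 22 (O6–Si–O9) | C=C[C@H](O3)/C=C(/C)C1=CC(=O)[C@](C)(O1)C(O[Si]3(C(C)C)C(C)C)C=C
F5 | step 11 | silylene-bridged macrocycle (C7=C8 closed, O6–Si(iPr)2–O9) | CC(C)[Si]1(C(C)C)OC2/C=C\[C@H](O1)/C=C(/C)C3=CC(=O)[C@]2(C)O3
F6 | step 18 | (6R,7R,8S,9R,10R)-3,10-epoxy-8,9-dihydroxy-1-oxogermacra-2,4Z,11(13)-trien-12,6-olide | C=C1C(=O)O[C@@H]2/C=C(/C)C3=CC(=O)[C@](C)(O3)[C@H](O)[C@@H](O)[C@@H]12
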